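Late in Wednesday's run the product is still creeping upward, at 57.5 % of the electrophile charged after 8.00 h, although the fast part was over by 1.00 h, when c_product stood at half of the charged c_nucleophile. Saturday's run shows the same stop, with 74.7 % at 2.00 h.

| flask | electrophile | nucleophile | protic impurity | solid base | remark | time |
|---|---|---|---|---|---|---|
| Wednesday's | 0.20 M | 0.14 M | 0.040 M | 0.30 M | run made earlier |  |
| Saturday's | 0.20 M | 0.30 M | 0.040 M | 0.30 M | run made earlier |  |
| noon | 0.20 M | 0.180 M | 0.0400 M | 0.300 M |  | 15 h |
| dawn | 0.20 M | 0.270 M | 0.0400 M | 0.300 M |  | 15 h |
| midnight | 0.20 M | 0.400 M | 0.0400 M | 0.300 M |  | 15 h |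

- Wednesday's (time / h: electrophile / %, product / %): 0.417: 73.5, 26.9; 1.00: 64.5, 35.1; 2.00: 59.1, 41.5; 3.00: 55.3, 44.8; 5.00: 49.2, 50.7; 6.00: 46.6, 53.0; 8.00: 42.3, 57.5
- Saturday's (time / h: electrophile / %, product / %): 0.417: 49.2, 51.0; 1.00: 33.7, 66.6; 2.00: 24.6, 74.7; 3.00: 19.9, 79.7; 5.00: 14.3, 85.6; 6.00: 12.2, 88.0; 8.00: 7.6, 91.6

(readings scatter by 0.3 percentage points)

* part of the electrophile that has reacted at the end, noon
* part of the electrophile that has reacted at the end, dawn
* part of the electrophile that has reacted at the end, midnight
* what raising the concentration of nucleophile from its lowest to its highest value here does to the part of the electrophile that has reacted (changes below 5 percentage points count as none) (it falls / it rises / no change)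

- given per volume of solution although it is solid: solid base
- on the list of suspects stand: nucleophile + acid set free <-> protonated nucleophile; protic impurity + free base -> quenched reagent; acid set free + free base <-> salt of the base; solid base <-> free base; acid set free -> by-product carried off; electrophile + nucleophile -> acid set free + product
- at the start none of the solid base is in solution

A ledger of the nucleophile explains this stop. At noon it is the limiting reagent, charged in a smaller amount than the electrophile. Each mole of it ends as product, as protonated nucleophile or as free nucleophile. Each mole of product also sets one mole of acid free, and that acid parks a second nucleophile unless something has relieved it. With little free nucleophile, the books close on: charged c_nucleophile = 2·c_product − b, where b is the relief.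

Wednesday's readings give b as 0.0392 M at 3.00 h and 0.0900 M at 8.00 h. Drawn straight against the root of time, these reach 0.138 M at 15 h. This is an estimate of the relief at the end, the acid no longer holding a nucleophile, and this reckoning, which is separate from the forecast's, assumes it to be the same in each flask.

The ceiling on c_product is then the smallest of charged c_electrophile, charged c_nucleophile and (charged c_nucleophile + b)/2. For noon the last entry gives 79.6 % of the electrophile. For dawn it gives 102 %, more than the electrophile charged, so the ledger sets no stop below completion there, and midnight's entry lies higher still.

The forecast reasons that “each acid released protonates a second nucleophile”. It gives 79.5 % for noon, 95.5 % for dawn and 99.7 % for midnight, and says of the trend: it rises.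

Noon gives 80.1 %, dawn 96.7 % and midnight >99.9 %, and the trend reads: it rises, by 20 percentage points. At 15.0 h noon holds 0.141 M of by-product carried off, 0.00471 M of salt of the base and 7.24 × 10⁻⁴ M of acid set free. These forms together put noon's b at 0.146 M, beside the 0.138 M carried forward from Wednesday.

    nucleophile + acid set free ⇌ protonated nucleophile, settled at all times (K = 3460 M⁻¹)
    protic impurity + free base → quenched reagent (k = 7.26 × 10⁻⁴ M⁻¹ s⁻¹)
    acid set free + free base ⇌ salt of the base, settled at all times (K = 40.6 M⁻¹)
    solid base ⇌ free base, rate k4*(cs4 - [free base]) while solid is left; crystals form when [free base] > cs4 (solubility = 0.160 M, k = 0.00184 s⁻¹)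
    acid set free → by-product carried off (k = 0.00186 s⁻¹)
    electrophile + nucleophile → acid set free + product (k = 0.00280 M⁻¹ s⁻¹)

Take dawn's flask with 0.068 M of nucleophile. There the relief entry gives 0.103 M, more than the charged nucleophile, so the ceiling is that charge, 34.0 % of the electrophile. The computed flask has reacted 34.0 % at 15.0 h, with 0.014 % of its nucleophile left.

The runs are calculated with made-up constants, noise included.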